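**Plan**

1. Retrosynthesis (locants of the target: ring C1–C6 with C1 quaternary, chlorovinyl C7=C8 on C1, C9 the carbon on C3): Br2 is removed from C3/C9 to leave a C3=C9 methylidene; C4–Cl and C6–Cl go back to alcohols of opposite configuration; C4–OH goes back to an allylic C–H, C7=C8 to a C1 ester and C6–OH to a ketone; then the ring bond C1–C2 is cut, and last the chain bond C4–C5.
2. Enabling feature: in ring C1–C6 the unit C2–C3(=C9) is a 2-substituted allyl group on quaternary C1, and C1 also bears carbonyl-level C7 and oxygen-level C6. C1 is therefore the α-carbon of a β-keto ester placed next to an allyl terminus.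
3. Forward: the chain C1–C6–C5–C4–C3(=C9)–C2 is joined by dianion alkylation (C4–C5); the only ring is closed at C1–C2 by palladium allylic alkylation; C6, C7/C8, C4 and C3/C9 are then elaborated in that order.
4. Stereochemistry: C1 comes from the chiral diphosphine in the ring closure. C6 comes from chelation-controlled reduction followed by SN2 chlorination. C4 comes from axial oxygen transfer from selenium followed by SN2 chlorination. C3 comes from axial opening of the bromonium ion, and the Z alkene from a kinetic Wittig reaction.

Key step: step 3

Assumption: the sense of induction of the diphosphine on this tethered enolate cannot be predicted with confidence. The ligand enantiomer that delivers 6 is to be assigned from the first run.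

**Route**

Step 1
Reactants: 1 methyl 2-methyl-3-oxobutanoate; 2 3-chloro-2-(chloromethyl)prop-1-ene
Product: 4 methyl 6-(chloromethyl)-2-methyl-3-oxohept-6-enoate, via keto ester dianion 3 (not isolated)
Conditions: NaH, THF, 0 °C; n-BuLi, 0 °C; added to 2 (3 equiv), THF, −78 → −20 °C; 1 M HCl
Reagents that add atoms: none
Why: Dianion (Huckin–Weiler) alkylation: the terminal carbanion of 3 is far more nucleophilic than the internal enolate carbon and displaces one chloride of the symmetrical dichloride, while the excess of 2 and the cold acidic quench should suppress double alkylation and premature ring closure by the second allylic chloride.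

Step 2
Reactants: 4 methyl 6-(chloromethyl)-2-methyl-3-oxohept-6-enoate
Product: 5 methyl 6-[(acetyloxy)methyl]-2-methyl-3-oxohept-6-enoate
Conditions: KOAc (1.5 equiv), AcOH (1 equiv), DMF, 60 °C
Reagents that add atoms: potassium acetate, CC(=O)[O-].[K+]
Why: SN2 displacement of the primary allylic chloride by acetate, buffered with acetic acid so that the keto ester stays protonated and cannot alkylate itself, installs a leaving group that palladium ionises but that an enolate alone does not displace.

Step 3
Reactants: 5 methyl 6-[(acetyloxy)methyl]-2-methyl-3-oxohept-6-enoate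
Product: 6 methyl (1R)-1-methyl-4-methylidene-2-oxocyclohexane-1-carboxylate
Conditions: Pd2(dba)3·CHCl3 (2.5 mol%), trans-N,N'-bis[2-(diphenylphosphanyl)benzoyl]cyclohexane-1,2-diamine (7.5 mol%, one enantiomer, chosen for 6), 1,1,3,3-tetramethylguanidine (1.1 equiv), toluene (0.02 M), 0 °C → rt
Reagents that add atoms: none
Why: Proposed new method: zerovalent palladium carrying the C2-symmetric diphosphine ionises the allylic acetate with inversion to a 2-substituted η3-allyl complex whose two CH2 termini are equivalent, tetramethylguanidine turns the β-keto ester into its enolate, and the enolate carbon C1 attacks a terminus on the face remote from the metal, which makes C1–C2 and leaves C3=C9 as the methylidene. The closest known reaction types are the palladium-catalysed asymmetric allylic alkylation of α-substituted β-keto esters with allyl acetate and a guanidine base, which sets a quaternary centre on the nucleophile, and the racemic palladium ring closure of 2-(acyloxymethyl)allyl chains onto stabilised carbanions; their combination in one enantioselective ring closure is what remains to be shown. The cyclohexanone ring is closed in a 6-(enolendo)-exo-tet manner, C1 displacing palladium from the terminus C2 with the enolate bond C1=C6 inside the new ring. The only new stereocentre, C1, is set by the ligand, whose chiral pocket differentiates the two enolate faces, the substrate offering no bias of its own. The step needs C- rather than O-alkylation, one regiochemical outcome and no uncatalysed pathway: because the tether sits on the central allyl carbon either terminus gives the same ring, the cyclic enol ether from attack by the C6 oxygen is an allyl enol ether that zerovalent palladium can re-ionise so that it should drain into the ketone, and an allylic acetate does not alkylate the enolate without the metal.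

Step 4
Reactants: 6 methyl (1R)-1-methyl-4-methylidene-2-oxocyclohexane-1-carboxylate
Product: 7 methyl (1R,2R)-2-hydroxy-1-methyl-4-methylidenecyclohexane-1-carboxylate
Conditions: Zn(BH4)2, Et2O, −20 → 0 °C; aq NH4Cl
Reagents that add atoms: none
Why: Chelation-controlled hydride reduction: zinc bridges the ketone and ester carbonyls, which holds the ester equatorial and the C1 methyl axial, so that hydride enters C6 along the axial path anti to that methyl and gives the equatorial alcohol trans to the ester (2R in the name of 7), the ester and the alkene being inert to Zn(BH4)2 at this temperature.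

Step 5
Reactants: 7 methyl (1R,2R)-2-hydroxy-1-methyl-4-methylidenecyclohexane-1-carboxylate
Product: 8 methyl (1S,2S)-2-chloro-1-methyl-4-methylidenecyclohexane-1-carboxylate
Conditions: PPh3, NCS, THF, 0 → 40 °C
Reagents that add atoms: N-chlorosuccinimide, O=C1CCC(=O)N1Cl
Why: Appel-type chlorination: chloride displaces the alkoxyphosphonium group at C6 in an SN2 step with inversion, placing chlorine cis to the ester, a displacement next to a quaternary ring carbon that is known for this reagent pair and is helped here by the ester, which disfavours ionisation and rearrangement, and by the absence of a hydrogen on C1.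

Step 6
Reactants: 8 methyl (1S,2S)-2-chloro-1-methyl-4-methylidenecyclohexane-1-carboxylate
Product: 9 [(1S,2S)-2-chloro-1-methyl-4-methylidenecyclohexyl]methanol
Conditions: i-Bu2AlH (2.5 equiv), CH2Cl2, −78 → 0 °C; aq potassium sodium tartrate
Reagents that add atoms: none
Why: Ester reduction by i-Bu2AlH to the neopentyl primary alcohol, the secondary chloride and the 1,1-disubstituted alkene being inert at low temperature.

Step 7
Reactants: 9 [(1S,2S)-2-chloro-1-methyl-4-methylidenecyclohexyl]methanol
Product: 10 (1S,2S)-2-chloro-1-methyl-4-methylidenecyclohexane-1-carbaldehyde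
Conditions: Dess–Martin periodinane, CH2Cl2, 0 °C → rt
Reagents that add atoms: none
Why: Dess–Martin oxidation under neutral conditions gives the aldehyde, which cannot enolise or lose HCl towards the quaternary carbon C1.

Step 8
Reactants: 10 (1S,2S)-2-chloro-1-methyl-4-methylidenecyclohexane-1-carbaldehyde
Product: 11 (1S,2S)-2-chloro-1-[(Z)-2-chloroethenyl]-1-methyl-4-methylidenecyclohexane
Conditions: [Ph3PCH2Cl]Cl, NaN(SiMe3)2, THF, −78 °C; then 10, −78 °C → rt
Reagents that add atoms: (chloromethyl)triphenylphosphonium chloride, ClC[P+](c1ccccc1)(c1ccccc1)c1ccccc1.[Cl-]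
Why: Wittig chloromethylenation: the lithium-free ylide Ph3P=CHCl adds to the hindered, non-enolisable aldehyde under kinetic control through the cis-oxaphosphetane, which should favour the Z chloroalkene, the E isomer being removed by chromatography.

Step 9
Reactants: 11 (1S,2S)-2-chloro-1-[(Z)-2-chloroethenyl]-1-methyl-4-methylidenecyclohexane
Product: 12 (1S,4S,5S)-5-chloro-4-[(Z)-2-chloroethenyl]-4-methyl-2-methylidenecyclohexan-1-ol
Conditions: SeO2 (0.3 equiv), t-BuOOH (2 equiv), CH2Cl2, rt
Reagents that add atoms: selenium dioxide (oxygen carrier), O=[Se]=O; tert-butyl hydroperoxide (terminal oxygen source), CC(C)(C)OO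
Why: Selenium dioxide allylic oxidation (ene reaction at C9 followed by [2,3]-sigmatropic shift): hydrogen should be taken from C4 and not from the neopentyl C2, and oxygen should be delivered axially to C4 in the chair with the C6 chlorine equatorial, the axial path on the other face being blocked by that chlorine, so that the new hydroxyl is trans to the C6 chlorine (1S in the name of 12).

Step 10
Reactants: 12 (1S,4S,5S)-5-chloro-4-[(Z)-2-chloroethenyl]-4-methyl-2-methylidenecyclohexan-1-ol
Product: 13 (1S,2S,4R)-2,4-dichloro-1-[(Z)-2-chloroethenyl]-1-methyl-5-methylidenecyclohexane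
Conditions: PPh3, Cl3CC(O)CCl3, CH2Cl2, 0 °C → rt
Reagents that add atoms: hexachloroacetone, ClC(Cl)(Cl)C(=O)C(Cl)(Cl)Cl
Why: Appel-type chlorination with hexachloroacetone, which converts secondary allylic alcohols into chlorides by SN2 with inversion and without allylic transposition, sets the C4 chlorine cis to the C6 chlorine.

Step 11
Reactants: 13 (1S,2S,4R)-2,4-dichloro-1-[(Z)-2-chloroethenyl]-1-methyl-5-methylidenecyclohexane
Product: 14 (1S,2R,4S,5S)-1-bromo-1-(bromomethyl)-2,4-dichloro-5-[(Z)-2-chloroethenyl]-5-methylcyclohexane
Conditions: Br2 (1.0 equiv), CH2Cl2, −78 °C, dark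
Reagents that add atoms: bromine, BrBr
Why: Electrophilic anti addition of bromine: the bromonium ion on C3=C9 should be opened by bromide at the tertiary carbon C3 along the axial direction of the chair that keeps both chlorines equatorial, giving axial bromine and equatorial CH2Br (the alternative would force CH2Br into a 1,3-diaxial clash with the chlorovinyl group), while the deactivated, hindered chloroalkene should not react at −78 °C with one equivalent.

**Compound list**

1 | methyl 2-methyl-3-oxobutanoate | COC(=O)C(C)C(C)=O | starting material
2 | 3-chloro-2-(chloromethyl)prop-1-ene | ClCC(=C)CCl | starting material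
3 | keto ester dianion (sodium lithium salt of doubly deprotonated 1) | [Na+].[Li+].[CH2-]C([O-])=C(C)C(=O)OC | intermediate
4 | methyl 6-(chloromethyl)-2-methyl-3-oxohept-6-enoate (racemic, C2 epimerisable) | COC(=O)C(C)C(=O)CCC(=C)CCl | intermediate
5 | methyl 6-[(acetyloxy)methyl]-2-methyl-3-oxohept-6-enoate (racemic, C2 epimerisable) | COC(=O)C(C)C(=O)CCC(=C)COC(C)=O | intermediate
6 | methyl (1R)-1-methyl-4-methylidene-2-oxocyclohexane-1-carboxylate | C[C@@]1(C(=O)OC)CC(=C)CCC1=O | intermediate
7 | methyl (1R,2R)-2-hydroxy-1-methyl-4-methylidenecyclohexane-1-carboxylate | C[C@@]1(C(=O)OC)CC(=C)CC[C@H]1O | intermediate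
8 | methyl (1S,2S)-2-chloro-1-methyl-4-methylidenecyclohexane-1-carboxylate | C[C@@]1(C(=O)OC)CC(=C)CC[C@@H]1Cl | intermediate
9 | [(1S,2S)-2-chloro-1-methyl-4-methylidenecyclohexyl]methanol | C[C@@]1(CO)CC(=C)CC[C@@H]1Cl | intermediate
10 | (1S,2S)-2-chloro-1-methyl-4-methylidenecyclohexane-1-carbaldehyde | C[C@@]1(C=O)CC(=C)CC[C@@H]1Cl | intermediate
11 | (1S,2S)-2-chloro-1-[(Z)-2-chloroethenyl]-1-methyl-4-methylidenecyclohexane | C[C@@]1(/C=C\Cl)CC(=C)CC[C@@H]1Cl | intermediate
12 | (1S,4S,5S)-5-chloro-4-[(Z)-2-chloroethenyl]-4-methyl-2-methylidenecyclohexan-1-ol | C[C@@]1(/C=C\Cl)CC(=C)[C@@H](O)C[C@@H]1Cl | intermediate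
13 | (1S,2S,4R)-2,4-dichloro-1-[(Z)-2-chloroethenyl]-1-methyl-5-methylidenecyclohexane | C[C@@]1(/C=C\Cl)CC(=C)[C@H](Cl)C[C@@H]1Cl | intermediate
14 | (1S,2R,4S,5S)-1-bromo-1-(bromomethyl)-2,4-dichloro-5-[(Z)-2-chloroethenyl]-5-methylcyclohexane | C[C@@]1(/C=C\Cl)C[C@@](Br)(CBr)[C@H](Cl)C[C@@H]1Cl | target

Total step count: 11
Longest linear sequence: 11 steps (1 → 14)

**Steps most likely to fail**

Step 3. The flexible, tethered enolate may be discriminated poorly by the ligand pocket, and part of the material may be held as the O-alkylated enol ether. The fallback sets out from 5 and gives up catalytic induction in favour of resolution. Ring closure with the achiral catalyst Pd(PPh3)4 and 1,1,3,3-tetramethylguanidine in THF, a known racemic Tsuji–Trost cyclisation, should give methyl rac-1-methyl-4-methylidene-2-oxocyclohexane-1-carboxylate F1. Zn(BH4)2 reduction as in step 4 should give the racemic trans-hydroxy ester methyl rac-(1R,2R)-2-hydroxy-1-methyl-4-methylidenecyclohexane-1-carboxylate F2. Esterification with (S)-2-methoxy-2-phenylacetic acid (N,N'-dicyclohexylcarbodiimide, 4-(dimethylamino)pyridine, CH2Cl2) gives two diastereomers, separated by chromatography or crystallisation: methyl (1R,2R)-2-{[(2S)-2-methoxy-2-phenylacetyl]oxy}-1-methyl-4-methylidenecyclohexane-1-carboxylate F3 and methyl (1S,2S)-2-{[(2S)-2-methoxy-2-phenylacetyl]oxy}-1-methyl-4-methylidenecyclohexane-1-carboxylate F4. K2CO3 in methanol cleaves F3, and the route is rejoined at 7.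

Step 9. The oxygen transfer to C4 may show poor facial selectivity, and some hydrogen abstraction at C2 may lower the yield. The fallback sets out from 11; the oxidation is run as in step 9 and the C4 epimers are separated. The unwanted epimer (1R,4S,5S)-5-chloro-4-[(Z)-2-chloroethenyl]-4-methyl-2-methylidenecyclohexan-1-ol F5 is inverted by a Mitsunobu reaction (PPh3, diisopropyl azodicarboxylate, 4-nitrobenzoic acid, THF, 0 °C) to (1S,4S,5S)-5-chloro-4-[(Z)-2-chloroethenyl]-4-methyl-2-methylidenecyclohexyl 4-nitrobenzoate F6. K2CO3 in methanol then releases the alcohol, and the route is rejoined at 12. The configuration at C4 then rests on an SN2 inversion and no longer on the facial preference of the sigmatropic shift.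

Step 8. Kinetic cis selectivity in oxaphosphetane formation may be weak for the chloro ylide, so that Z and E chloroalkenes form in comparable amounts and are hard to separate. The fallback sets out from 10. Stork–Zhao olefination ([Ph3PCH2I]I, NaN(SiMe3)2, THF–DMPU, −78 °C), which is reliably cis-selective, should give (1S,2S)-2-chloro-1-[(Z)-2-iodoethenyl]-1-methyl-4-methylidenecyclohexane F7. Iodine–lithium exchange (t-BuLi, 2 equiv, Et2O, −78 °C) and quenching of the configurationally stable alkenyllithium with C2Cl6 puts chlorine in place of iodine with retention, and the route is rejoined at 11.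

**Further compounds**

F1 | step 3 | methyl rac-1-methyl-4-methylidene-2-oxocyclohexane-1-carboxylate (racemate of 6) | C[C@@]1(C(=O)OC)CC(=C)CCC1=O.C[C@]1(C(=O)OC)CC(=C)CCC1=O
F2 | step 3 | methyl rac-(1R,2R)-2-hydroxy-1-methyl-4-methylidenecyclohexane-1-carboxylate (racemate of 7) | C[C@@]1(C(=O)OC)CC(=C)CC[C@H]1O.C[C@]1(C(=O)OC)CC(=C)CC[C@@H]1O
F3 | step 3 | methyl (1R,2R)-2-{[(2S)-2-methoxy-2-phenylacetyl]oxy}-1-methyl-4-methylidenecyclohexane-1-carboxylate | C[C@@]1(C(=O)OC)CC(=C)CC[C@H]1OC(=O)[C@@H](OC)c1ccccc1
F4 | step 3 | methyl (1S,2S)-2-{[(2S)-2-methoxy-2-phenylacetyl]oxy}-1-methyl-4-methylidenecyclohexane-1-carboxylate | C[C@]1(C(=O)OC)CC(=C)CC[C@@H]1OC(=O)[C@@H](OC)c1ccccc1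
F5 | step 9 | (1R,4S,5S)-5-chloro-4-[(Z)-2-chloroethenyl]-4-methyl-2-methylidenecyclohexan-1-ol | C[C@@]1(/C=C\Cl)CC(=C)[C@H](O)C[C@@H]1Cl
F6 | step 9 | (1S,4S,5S)-5-chloro-4-[(Z)-2-chloroethenyl]-4-methyl-2-methylidenecyclohexyl 4-nitrobenzoate | C[C@@]1(/C=C\Cl)CC(=C)[C@@H](OC(=O)c2ccc(cc2)[N+](=O)[O-])C[C@@H]1Cl
F7 | step 8 | (1S,2S)-2-chloro-1-[(Z)-2-iodoethenyl]-1-methyl-4-methylidenecyclohexane | C[C@@]1(/C=C\I)CC(=C)CC[C@@H]1Cl
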